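**Retrosynthetic overview**
1. Target 22 ⇐ methyl ester 21 (aldehyde-assisted ester cleavage) ⇐ diol 15 + trienoic acid 19 (C6–O acylation); 19 ⇐ hexadienal 16 + malonic acid 17.
2. 15 ⇐ 13 by α-face hydroxylation of the C9 ester enolate.
3. 13 ⇐ 10 + 11: ring B is cut at C9–C10 (a tertiary C10 radical, made by hydrogen-atom transfer to a methylidene group, adds to the enal-ester) and at C7–C8 (aldol condensation).
4. 10 ⇐ 3-methylcyclohex-2-enone 1: conjugate methylation (C4), asymmetric glyoxylate aldol (C5, C6), methylenation (C10 methyl carbon), ester-to-aldehyde reduction.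
5. Ring order: ring A is carried in from 1; ring B is formed in the annulation of step 6.

Assumption: positions use drimane numbering (C1–C12). The target is made as drawn (open 11-acid/12-aldehyde), which is the ring-chain tautomer of its 12-hydroxy-11,12-olide.

**Route**

Step 1
Reactants: 1 3-methylcyclohex-2-en-1-one
Product: 3 [(3,3-dimethylcyclohex-1-en-1-yl)oxy]trimethylsilane, via magnesium enolate 2 (not isolated)
Conditions: MeMgBr, CuI (5 mol %), LiCl (10 mol %), Me3SiCl, THF, −40 → 0 °C; Et3N, pentane work-up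
Reagents that add atoms: methylmagnesium bromide (C[Mg]Br); chlorotrimethylsilane (C[Si](C)(C)Cl)
Why: Copper-catalysed conjugate addition of the methyl Grignard reagent builds the C4 gem-dimethyl carbon, and in situ silylation fixes the enolate regiospecifically towards C5; no stereocenter is formed.

Step 2
Reactants: 3 [(3,3-dimethylcyclohex-1-en-1-yl)oxy]trimethylsilane; 4 ethyl glyoxylate
Product: 6 ethyl (2R)-2-[(1R)-2,2-dimethyl-6-oxocyclohexyl]-2-hydroxyacetate, via silyl aldol ether 5 (not isolated)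
Conditions: ScCl3(THF)3 (10 mol %), AgSbF6 (10 mol %), Ph-pybox (11 mol %, the antipode that directs Re-face attack on 4), CH2Cl2, −78 °C; then 1 M HCl, THF
Reagents that add atoms: none
Why: Catalytic enantioselective Mukaiyama aldol addition: the scandium–pybox complex chelates the glyoxylate so that the Si face of the enol silane attacks its Re face, which sets C5 (R) and C6 (R) in the syn relationship that becomes 5α-H/6α-O; the sense of induction of the ligand has to be confirmed experimentally.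

Step 3
Reactants: 6 ethyl (2R)-2-[(1R)-2,2-dimethyl-6-oxocyclohexyl]-2-hydroxyacetate
Product: 7 ethyl (2R)-2-[(1R)-2,2-dimethyl-6-oxocyclohexyl]-2-(triethylsilyloxy)acetate
Conditions: Et3SiOTf, 2,6-lutidine, CH2Cl2, −78 °C
Reagents that add atoms: triethylsilyl trifluoromethanesulfonate (CC[Si](CC)(CC)OS(=O)(=O)C(F)(F)F)
Why: Silyl ether formation blocks retro-aldol cleavage and protects the carbinol through the later α-oxy aldehyde stage; no stereocenter is touched.

Step 4
Reactants: 7 ethyl (2R)-2-[(1R)-2,2-dimethyl-6-oxocyclohexyl]-2-(triethylsilyloxy)acetate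
Product: 8 ethyl (2R)-2-[(1S)-2,2-dimethyl-6-methylidenecyclohexyl]-2-(triethylsilyloxy)acetate
Conditions: Zn, CH2Br2, TiCl4, THF/CH2Cl2, 0 °C → rt
Reagents that add atoms: dibromomethane (BrCBr)
Why: Takai–Lombardo methylenation: the non-basic zinc/titanium reagent converts the ketone into the exocyclic alkene without epimerising C5 or eliminating the β-silyloxy group, and leaves the ester alone (the C5 descriptor changes only through priorities).

Step 5
Reactants: 8 ethyl (2R)-2-[(1S)-2,2-dimethyl-6-methylidenecyclohexyl]-2-(triethylsilyloxy)acetate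
Product: 10 (2R)-2-[(1S)-2,2-dimethyl-6-methylidenecyclohexyl]-2-(triethylsilyloxy)acetaldehyde, via aluminium hemiacetal 9 (not isolated)
Conditions: i-Bu2AlH (1.1 equiv), CH2Cl2, −78 °C; then MeOH, aq. sodium potassium tartrate
Reagents that add atoms: none
Why: Partial reduction of the α-silyloxy ester stops at the aluminium hemiacetal, which gives the aldehyde on work-up; the non-basic conditions leave C6 intact.

Step 6 (key step)
Reactants: 10 (2R)-2-[(1S)-2,2-dimethyl-6-methylidenecyclohexyl]-2-(triethylsilyloxy)acetaldehyde; 11 methyl (2E)-4-oxobut-2-enoate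
Product: 13 methyl (4S,4aS,8aS)-2-formyl-4-hydroxy-5,5,8a-trimethyl-1,4,4a,5,6,7,8,8a-octahydronaphthalene-1-carboxylate (methyl 6α-hydroxy-12-oxodrim-7-en-11-oate; C9 epimers), via hydroxy aldehyde 12 (not isolated)
Conditions: 11 (3 equiv), Fe(acac)3 (30 mol %), PhSiH3 (2.5 equiv), EtOH, 0 °C → rt; then 2 M HCl (aq), THF, 40 °C
Reagents that add atoms: none
Why: Hydrogen-atom-transfer-initiated radical–polar crossover annulation (Giese addition, then aldol): the iron hydride puts H on the methylidene carbon and the tertiary C10 radical adds to the carbon of 11 that is β to the formyl group, anti to the bulky C5 side chain, which makes the C9–C10 bond and the 10β-methyl quaternary centre. The resulting α-formyl radical is reduced to the enolate, which closes ring B onto the C7 aldehyde, and acid then dehydrates to the C7=C8 enal and removes the silyl group (C7/C8 stereo is erased; C9 is reset in step 7).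

Step 7
Reactants: 13 methyl 6α-hydroxy-12-oxodrim-7-en-11-oate (C9 epimers)
Product: 15 methyl (1S,4S,4aS,8aS)-2-formyl-1,4-dihydroxy-5,5,8a-trimethyl-1,4,4a,5,6,7,8,8a-octahydronaphthalene-1-carboxylate, via lithium amino alkoxide 14 (not isolated)
Conditions: morpholine/n-BuLi (2.1 equiv), THF, −78 °C; LiN(i-Pr)2 (1.5 equiv), −78 → −40 °C; 2-(benzenesulfonyl)-3-phenyloxaziridine, −78 °C; then 1 M HCl
Reagents that add atoms: 2-(benzenesulfonyl)-3-phenyloxaziridine (O=S(=O)(N1OC1c1ccccc1)c1ccccc1)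
Why: Davis α-hydroxylation of the C9 ester enolate with the enal masked in situ as its lithium α-amino alkoxide (this also blocks γ-deprotonation at C6): the oxaziridine attacks from the α face, opposite the axial C10 methyl group, giving the 9α-hydroxy-9β-ester from either C9 epimer.

Step 8
Reactants: 16 (2E,4E)-hexa-2,4-dienal; 17 malonic acid
Product: 19 (2E,4E,6E)-octa-2,4,6-trienoic acid, via dienylidenemalonic acid 18 (not isolated)
Conditions: pyridine, piperidine (cat.), 90 °C; then aq. HCl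
Reagents that add atoms: none
Why: Knoevenagel–Doebner condensation with decarboxylation extends the dienal by two carbons and gives the all-E acid under thermodynamic control.

Step 9
Reactants: 15 methyl 6α,9α-dihydroxy-12-oxodrim-7-en-11-oate; 19 (2E,4E,6E)-octa-2,4,6-trienoic acid
Product: 21 methyl (1S,4S,4aS,8aS)-2-formyl-1-hydroxy-5,5,8a-trimethyl-4-[(2E,4E,6E)-octa-2,4,6-trienoyloxy]-1,4,4a,5,6,7,8,8a-octahydronaphthalene-1-carboxylate, via mixed anhydride 20 (not isolated)
Conditions: 19 (1.5 equiv), 2,4,6-trichlorobenzoyl chloride, Et3N, THF, rt; then 15, DMAP, toluene, rt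
Reagents that add atoms: none
Why: Yamaguchi esterification acylates the secondary, equatorial 6α-hydroxyl, while the tertiary C9 hydroxyl is too hindered to react; no stereocenter is affected.

Step 10
Reactants: 21 methyl ester of the target
Product: 22 (1S,4S,4aS,8aS)-2-formyl-1-hydroxy-5,5,8a-trimethyl-4-[(2E,4E,6E)-octa-2,4,6-trienoyloxy]-1,4,4a,5,6,7,8,8a-octahydronaphthalene-1-carboxylic acid (target)
Conditions: LiOH (1.5 equiv), THF/H2O (3:1), 0 °C; then 1 M HCl to pH 3
Reagents that add atoms: lithium hydroxide ([Li+].[OH-])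
Why: Neighbouring-group-assisted saponification: hydroxide adds to the C12 aldehyde and the hydrate anion attacks the adjacent C11 methyl ester through a five-membered ring (as in 2-formylbenzoates), so this ester should cleave at 0 °C while the conjugated secondary trienoate survives.

**Compound list**
1 | 3-methylcyclohex-2-en-1-one | CC1=CC(=O)CCC1 | starting material
2 | bromomagnesium 3,3-dimethylcyclohex-1-en-1-olate | CC1(C)C=C(O[Mg]Br)CCC1 | intermediate
3 | [(3,3-dimethylcyclohex-1-en-1-yl)oxy]trimethylsilane | CC1(C)C=C(O[Si](C)(C)C)CCC1 | intermediate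
4 | ethyl glyoxylate | CCOC(=O)C=O | starting material
5 | ethyl (2R)-2-[(1R)-2,2-dimethyl-6-oxocyclohexyl]-2-(trimethylsilyloxy)acetate | CCOC(=O)[C@H](O[Si](C)(C)C)[C@@H]1C(=O)CCCC1(C)C | intermediate
6 | ethyl (2R)-2-[(1R)-2,2-dimethyl-6-oxocyclohexyl]-2-hydroxyacetate | CCOC(=O)[C@H](O)[C@@H]1C(=O)CCCC1(C)C | intermediate
7 | ethyl (2R)-2-[(1R)-2,2-dimethyl-6-oxocyclohexyl]-2-(triethylsilyloxy)acetate | CCOC(=O)[C@H](O[Si](CC)(CC)CC)[C@@H]1C(=O)CCCC1(C)C | intermediate
8 | ethyl (2R)-2-[(1S)-2,2-dimethyl-6-methylidenecyclohexyl]-2-(triethylsilyloxy)acetate | CCOC(=O)[C@H](O[Si](CC)(CC)CC)[C@@H]1C(=C)CCCC1(C)C | intermediate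
9 | diisobutylaluminium ethyl hemiacetal of 10 (hemiacetal carbon undefined) | CCOC(O[Al](CC(C)C)CC(C)C)[C@H](O[Si](CC)(CC)CC)[C@@H]1C(=C)CCCC1(C)C | intermediate
10 | (2R)-2-[(1S)-2,2-dimethyl-6-methylidenecyclohexyl]-2-(triethylsilyloxy)acetaldehyde | O=C[C@H](O[Si](CC)(CC)CC)[C@@H]1C(=C)CCCC1(C)C | intermediate
11 | methyl (2E)-4-oxobut-2-enoate | COC(=O)/C=C/C=O | starting material
12 | methyl (4R,4aS,8aS)-2-formyl-3-hydroxy-5,5,8a-trimethyl-4-(triethylsilyloxy)decahydronaphthalene-1-carboxylate (C1, C2, C3 undefined) | CC[Si](CC)(CC)O[C@H]1C(O)C(C=O)C(C(=O)OC)[C@@]2(C)CCCC(C)(C)[C@H]12 | intermediate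
13 | methyl (4S,4aS,8aS)-2-formyl-4-hydroxy-5,5,8a-trimethyl-1,4,4a,5,6,7,8,8a-octahydronaphthalene-1-carboxylate (C1 epimers) | O[C@H]1C=C(C=O)C(C(=O)OC)[C@@]2(C)CCCC(C)(C)[C@H]12 | intermediate
14 | dilithium salt of 13: C6 alkoxide, C12 morpholine hemiaminal alkoxide | [Li]O[C@H]1C=C(C(O[Li])N3CCOCC3)C(C(=O)OC)[C@@]2(C)CCCC(C)(C)[C@H]12 | intermediate
15 | methyl (1S,4S,4aS,8aS)-2-formyl-1,4-dihydroxy-5,5,8a-trimethyl-1,4,4a,5,6,7,8,8a-octahydronaphthalene-1-carboxylate | O[C@H]1C=C(C=O)[C@](O)(C(=O)OC)[C@@]2(C)CCCC(C)(C)[C@H]12 | intermediate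
16 | (2E,4E)-hexa-2,4-dienal | C/C=C/C=C/C=O | starting material
17 | malonic acid | OC(=O)CC(=O)O | starting material
18 | 2-[(2E,4E)-hexa-2,4-dien-1-ylidene]propanedioic acid | C/C=C/C=C/C=C(C(=O)O)C(=O)O | intermediate
19 | (2E,4E,6E)-octa-2,4,6-trienoic acid | C/C=C/C=C/C=C/C(=O)O | intermediate
20 | (2E,4E,6E)-octa-2,4,6-trienoic 2,4,6-trichlorobenzoic anhydride | C/C=C/C=C/C=C/C(=O)OC(=O)c1c(Cl)cc(Cl)cc1Cl | intermediate
21 | methyl (1S,4S,4aS,8aS)-2-formyl-1-hydroxy-5,5,8a-trimethyl-4-[(2E,4E,6E)-octa-2,4,6-trienoyloxy]-1,4,4a,5,6,7,8,8a-octahydronaphthalene-1-carboxylate | C/C=C/C=C/C=C/C(=O)O[C@H]1C=C(C=O)[C@](O)(C(=O)OC)[C@@]2(C)CCCC(C)(C)[C@H]12 | intermediate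
22 | (1S,4S,4aS,8aS)-2-formyl-1-hydroxy-5,5,8a-trimethyl-4-[(2E,4E,6E)-octa-2,4,6-trienoyloxy]-1,4,4a,5,6,7,8,8a-octahydronaphthalene-1-carboxylic acid | C/C=C/C=C/C=C/C(=O)O[C@H]1C=C(C=O)[C@](O)(C(=O)O)[C@@]2(C)CCCC(C)(C)[C@H]12 | target

**Step count and risks**
Total steps: 10. Longest linear sequence: 9 (steps 1–7, 9, 10).

Step 6 (annulation). Likely failures are reduction of the alkene before it is trapped, β-scission of the C5–C6 bond in the C10 radical, or poor facial selectivity at C10. The fallback sets out from 10 and ties the acceptor on first: a DABCO-mediated Morita–Baylis–Hillman reaction of 10 with 11 gives methyl (5R)-5-[(1S)-2,2-dimethyl-6-methylidenecyclohexyl]-3-formyl-4-hydroxy-5-(triethylsilyloxy)pent-2-enoate F1. Under the Fe(acac)3/PhSiH3 conditions the C10 radical then cyclises intramolecularly (6-endo) onto the acrylate-type carbon C9, which gives 12. The route is rejoined at 12, which goes on to 13 by the acid treatment of step 6.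

Step 7 (C9 hydroxylation). The transient aldehyde protection may be incomplete, leading to attack at the enal or γ-deprotonation. The fallback sets out from 13 and uses a discrete protecting group: ethylene glycol and PPTS in benzene at reflux give methyl (4S,4aS,8aS)-2-(1,3-dioxolan-2-yl)-4-hydroxy-5,5,8a-trimethyl-1,4,4a,5,6,7,8,8a-octahydronaphthalene-1-carboxylate F2. KN(SiMe3)2 (2.2 equiv) and the same oxaziridine hydroxylate the potassium enolate from the α face to give methyl (1S,4S,4aS,8aS)-2-(1,3-dioxolan-2-yl)-1,4-dihydroxy-5,5,8a-trimethyl-1,4,4a,5,6,7,8,8a-octahydronaphthalene-1-carboxylate F3. 1 M HCl in THF removes the acetal and the route is rejoined at 15.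

Step 2 (asymmetric aldol). The nucleophilic carbon is neopentyl, so rate, syn/anti ratio or ee may be poor, and the β-hydroxy ketone can undergo retro-aldol. The fallback sets out from 1 and replaces the enol silane by an allylsilane: the copper-catalysed methyl addition is quenched with N-phenylbis(trifluoromethanesulfonimide) to give 3,3-dimethylcyclohex-1-en-1-yl trifluoromethanesulfonate F4. Kumada coupling with Me3SiCH2MgCl (Pd(PPh3)4, THF) gives [(3,3-dimethylcyclohex-1-en-1-yl)methyl]trimethylsilane F5. Its scandium–pybox-catalysed Hosomi–Sakurai addition to 4 (anti SE2') gives ethyl (2R)-2-[(1S)-2,2-dimethyl-6-methylidenecyclohexyl]-2-hydroxyacetate F6 with the methylidene group already in place. Silylation with Et3SiOTf rejoins the route at 8.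

Further compounds
F1 | step 6 | methyl (5R)-5-[(1S)-2,2-dimethyl-6-methylidenecyclohexyl]-3-formyl-4-hydroxy-5-(triethylsilyloxy)pent-2-enoate (C4 and alkene geometry undefined) | COC(=O)C=C(C=O)C(O)[C@H](O[Si](CC)(CC)CC)[C@@H]1C(=C)CCCC1(C)C
F2 | step 7 | methyl (4S,4aS,8aS)-2-(1,3-dioxolan-2-yl)-4-hydroxy-5,5,8a-trimethyl-1,4,4a,5,6,7,8,8a-octahydronaphthalene-1-carboxylate (C1 epimers) | O[C@H]1C=C(C3OCCO3)C(C(=O)OC)[C@@]2(C)CCCC(C)(C)[C@H]12
F3 | step 7 | methyl (1S,4S,4aS,8aS)-2-(1,3-dioxolan-2-yl)-1,4-dihydroxy-5,5,8a-trimethyl-1,4,4a,5,6,7,8,8a-octahydronaphthalene-1-carboxylate | O[C@H]1C=C(C3OCCO3)[C@](O)(C(=O)OC)[C@@]2(C)CCCC(C)(C)[C@H]12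
F4 | step 2 | 3,3-dimethylcyclohex-1-en-1-yl trifluoromethanesulfonate | CC1(C)C=C(OS(=O)(=O)C(F)(F)F)CCC1
F5 | step 2 | [(3,3-dimethylcyclohex-1-en-1-yl)methyl]trimethylsilane | CC1(C)C=C(C[Si](C)(C)C)CCC1
F6 | step 2 | ethyl (2R)-2-[(1S)-2,2-dimethyl-6-methylidenecyclohexyl]-2-hydroxyacetate | CCOC(=O)[C@H](O)[C@@H]1C(=C)CCCC1(C)C
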